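**Target.** Mutafran C (13) is methyl 4-[(2R,5S)-5-[(3E,11E)-12-bromododeca-3,11-dien-1-yn-1-yl]oxolan-2-yl]butanoate. The chain is numbered from the ester carbon C1 to the bromine-bearing carbon C20; the oxolane is O, C5, C6, C7, C8, with C5 = R and C8 = S (2,5-trans).

## Structural features

Mutafran C is a linear C20 fatty acid methyl ester in which C5 and C8 are bridged by oxygen, giving a single oxolane (O, C5, C6, C7, C8). C5 carries the saturated arm C4–C3–C2–C1(=O)OMe. C8 carries an E-enyne (C9≡C10–C11=C12) that runs through six methylenes (C13–C18) to a terminal E-bromoalkene (C19=C20–Br). The only stereocentres are C5 (R) and C8 (S); they are not adjacent but face each other across the ring oxygen in a trans relationship, and the two E alkenes are the only other stereochemical elements. The fragile groups are the alkenyl bromide (transition metals, organolithiums), the conjugated enyne (hydrogenation, hydrometalation, radicals), the methyl ester (hydroxide, hydride) and the C8–H, which is propargylic and α to oxygen, so late steps must be mild, non-reductive and only weakly basic. The real difficulty is the trans oxolane: the C5 side chain is three plain methylenes with no functional handle, so the C5 configuration has to be relayed from C8 during ring closure. The key step uses the fact that C5 is bonded to the ring oxygen and to a CH2 (C4) followed by exactly a propanoate unit (C3–C1). C4 is the radical centre left behind when the C8 oxygen closes 5-exo onto a C4=C5 alkene, and C3–C1 is an acrylate that can capture it.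

## Logic of the disconnections

**13 ⇒ 7 + 12.** The C10–C11 bond (sp–sp2) is cut. It separates the chiral, polar head from the achiral lipid tail, and the E geometry of C11=C12 is carried in ready-made by 12. The gain is two fragments of similar size made in parallel, with the sensitive tail arriving last. The forward step must insert palladium into the C–I bond and ignore the C–Br bond of 12 and of 13, under a base mild enough for the ester and C8–H.

**12 ⇒ 10 ⇒ 8.** The C11–I bond and then the C20–Br bond are cut, each haloalkene going back to a terminal alkyne. Syn hydrometalation followed by halogenolysis gives only E alkenes, and 8 already holds all ten carbons. The tail then needs no C–C bond formation. The first forward step must stop after one of two identical alkynes, and the second must add to the alkyne of 10 without touching its bromoalkene.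

**7 ⇒ 6.** The C10–H bond is traced back to a C10–Si bond. The cap is needed because the key step cannot carry a free terminal alkyne. No skeletal change results. The forward desilylation must spare the ester and C8.

**6 ⇒ 4 + 5.** The O–C5 and C4–C3 bonds are cut. This removes the ring, the C5 stereocentre and the whole ester arm at once, leaving an acyclic alkenol with one stereocentre and a commodity acceptor. The forward step must close 5-exo trans to the C8 substituent, add the C4 radical to 5 exactly once before reduction, and leave the silylalkyne and the propargylic carbinol intact under O2 and cobalt.

**4 ⇒ 3.** The C8–H bond of the carbinol is cut, turning the stereocentre into a carbonyl. C8 is the only centre that needs external asymmetric induction, and a ketone flanked by an alkyne and a CH2 is well differentiated for transfer hydrogenation. The precursor becomes achiral. The forward step must be highly enantioselective, since C8 fixes C5 and the enantiomeric purity of 13, and must not reduce C≡C or C=C.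

**3 ⇒ 1 + 2.** The C8–C9 bond is cut into an acyl and an alkynyl partner, both purchasable. This reaches the ketone oxidation level directly and saves an addition/oxidation pair. The forward coupling must outrun ketene formation from enolisable 1.

## Other disconnections considered

**Alternative 1:** The cut is the C9≡C10 triple bond, with C1 and C19 temporarily joined through an ester oxygen. In the forward key step the methyl-capped diyne ester A1 would be treated with Mo(≡C-C6H4-4-OMe)(OSiPh3)3 and 5 Å molecular sieves. The two alkynes exchange, but-2-yne A3 is expelled and trapped, and the 19-membered macrolactone A2 closes. Methanolysis would then release the methyl ester and a C19 hydroxyl, which is oxidised and converted by Takai bromo-olefination into the C19=C20–Br terminus.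
- In favour: alkyne metathesis leaves the C11=C12 alkene and its geometry alone and tolerates esters and ethers. The tether turns a statistical cross-metathesis into a ring closure, and a 19-membered cycloalkyne should be unstrained. On the join at the triple bond it is the better plan in chemoselectivity, because no palladium is used and no two alkenyl halides have to be told apart. It is equal in convergence.
- Against: it does nothing for the trans oxolane, which must still be built beforehand, most simply by chemistry like that of step 3. A conjugated enyne is a demanding metathesis partner, high dilution is needed, and the carboxyl must be carried as the free acid for the esterification.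
- Comparison: three operations follow the ring closure, and the final bromo-olefination is less geometrically secure than the hydrozirconation used for 12. In structure it solves a problem the chosen plan handles in one coupling, in mechanism it is cleaner at the alkyne, and in step economy it is clearly longer.

**Alternative 2:** The cut is a ring C–O bond (O–C8), with both side arms taken back to hydroxymethyl groups. In the forward key step the meso diepoxide A4 would be treated with water and one enantiomer of Co(salen)(OAc). Only the S epoxide is hydrolysed at its terminal carbon, and the new secondary hydroxyl opens the R epoxide at its internal carbon with inversion, 5-exo, giving the C2-symmetric trans diol A5.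
- In favour: both stereocentres and the trans relationship arise from an achiral substrate and one cheap catalyst. The trans geometry follows stereospecifically from SN2 inversion and not from a kinetic preference; on this point it is better than the chosen plan, whose trans selectivity is substrate-controlled. The C2 symmetry means a monofunctionalisation gives one product whichever hydroxyl reacts.
- Against: A4 must be free of its chiral diastereomers, which form alongside it in a non-selective double epoxidation and would feed other stereoisomers into the cascade. A5 is far from the target. One arm must become the alkyne through a configurationally labile α-alkoxy aldehyde, and the other must be extended by three carbons to the ester before any alkyne is present.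
- Comparison: it is superior in stereochemical certainty and in having a polar, predictable mechanism. It is much worse in step economy, needing roughly twice the operations to reach the stage of 7.

**Alternative 3:** The cut is O–C5 together with C5–C4, through an oxonium ylide. In the forward key step the diazoketone A6 would react with Cu(acac)2 to give a copper carbene at C5. The allyl ether oxygen on C8 attacks it to form a five-membered oxonium ylide, and the allyl group shifts [2,3] from oxygen to C5, giving the trans oxolan-3-one A7.
- In favour: like the chosen step it forms one C–O bond, one C–C bond, the ring and the C5 stereocentre in a single operation, so it is equal in bond count. The trans preference of this rearrangement on exactly this ring type rests on a compact, well-defined transition state and is at least as secure as that of the radical cyclisation, probably more so. No radical is generated near an alkyne.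
- Against: A7 carries a C6 ketone that the target lacks and that must be removed over several steps, during which C5, now α to the carbonyl, can epimerise. The allyl arm is one carbon short and needs cross-metathesis with an acrylate and then alkene hydrogenation. The silyloxymethyl arm must still be turned into the alkyne. The diazoketone requires hazardous diazo chemistry, and C–H insertion or [1,2]-shift can compete.
- Comparison: equal or better on stereocontrol and mechanism, clearly worse on step economy and on residual functionality. The chosen step delivers the ester arm at its final length and oxidation level.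

Key step: step 3

**Remarks on the chemistry.**
- The C8–O bond of 4 is never broken, so the S carbinol of 4 becomes C8 (S) of 13. The (S,S) enantiomer of the ruthenium catalyst is the one expected to give this carbinol.
- The triisopropylsilyl cap of 4 is kept unchanged.
- The ynone 3 is made directly at the ketone oxidation level from the acid chloride.

## Route

Step 1
Reactants: 1 pent-4-enoyl chloride; 2 (triisopropylsilyl)acetylene
Product: 3 1-(triisopropylsilyl)hept-6-en-1-yn-3-one
Conditions: PdCl2(PPh3)2 (2 mol%), CuI (4 mol%), Et3N (1.2 equiv), THF, rt
Reagents that add atoms: none
Why: Acyl Sonogashira coupling: the copper acetylide of 2 transmetalates to the acylpalladium chloride formed from 1, and reductive elimination gives the ynone; only a slight excess of amine in THF keeps ketene formation from the enolisable acid chloride low, and the isolated terminal alkene is inert.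

Step 2
Reactants: 3 1-(triisopropylsilyl)hept-6-en-1-yn-3-one
Product: 4 (S)-1-(triisopropylsilyl)hept-6-en-1-yn-3-ol
Conditions: Ru[(S,S)-TsDPEN](p-cymene) (1 mol%, preformed from RuCl[(S,S)-TsDPEN](p-cymene) and KOH), i-PrOH, rt
Reagents that add atoms: none
Why: Noyori asymmetric transfer hydrogenation of an α,β-acetylenic ketone; in the six-membered Ru–H/N–H transition state the alkynyl group takes the place of the unsaturated substituent, so the (S,S) ligand should deliver hydride to the face that gives the S carbinol. The base-free conditions protect the ynone, and neither C≡C nor the terminal C=C is reduced.

Step 3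
Reactants: 4 (S)-1-(triisopropylsilyl)hept-6-en-1-yn-3-ol; 5 methyl acrylate
Product: 6 methyl 4-[(2R,5S)-5-[(triisopropylsilyl)ethynyl]oxolan-2-yl]butanoate
Conditions: Co(CF3COCHCOCH3)2 (10 mol%), O2 (1 atm), 5 (10 equiv), cyclohexa-1,4-diene (20 equiv), PhMe, 60 °C
Reagents that add atoms: none
Why: The closest known reaction type is the Mukaiyama-type aerobic oxidative cyclisation of 1-substituted pent-4-en-1-ols by divalent cobalt bis(β-diketonates), in its alkylative variant where the ring-closed radical is intercepted by an acrylate before hydrogen-atom transfer. The cobalt diketonate takes up O2 and the carbinol of 4; the resulting trivalent cobalt oxidant activates C4=C5, and the bound hydroxyl oxygen attacks C5 in a 5-exo-trig closure (O–C5), leaving a primary radical at C4 and returning cobalt to the divalent state. This nucleophilic radical is polarity-matched to the electron-poor alkene 5 and should add to its β-carbon (C4–C3) faster than it takes hydrogen from the diene, while the resulting electrophilic α-ester radical is matched to the hydridic C–H of cyclohexa-1,4-diene and is quenched at C2. The cyclohexadienyl radical feeds the reduction of the cobalt–dioxygen species, so the net by-products are water and benzene. The new stereocentre C5 is controlled by the existing S centre C8: in a chair-like transition state the alkynyl group sits pseudo-equatorial, which places the C5 arm trans to it and gives the 2R,5S oxolane, while C8 keeps its C–O bond and its configuration. The step needs trans selectivity, carbon capture ahead of simple reduction but by one acrylate only, and an untouched alkyne; these are secured respectively by the C8 substituent, by the balance of excess 5 against the hydrogen donor, and by the bulky silyl cap, which removes the acidic alkyne hydrogen and shields the triple bond from radicals and cobalt. A propargylic carbinol is slimmer than the alkyl or aryl carbinols normally used, so the level of trans selectivity is the main open point.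

Step 4
Reactants: 6 methyl 4-[(2R,5S)-5-[(triisopropylsilyl)ethynyl]oxolan-2-yl]butanoate
Product: 7 methyl 4-[(2R,5S)-5-ethynyloxolan-2-yl]butanoate
Conditions: Bu4NF (1.2 equiv), AcOH (1.2 equiv), THF, 0 °C to rt
Reagents that add atoms: none
Why: Fluoride-induced protodesilylation of the C(sp)–Si bond; buffering with acetic acid protonates the acetylide at once and keeps the medium from saponifying the ester or epimerising C8, and no stereocentre is involved.

Step 5
Reactants: 8 deca-1,9-diyne
Product: 10 (E)-1-bromodec-1-en-9-yne, via (E)-dec-1-en-9-yn-1-ylzirconocene chloride 9 (not isolated)
Conditions: Cp2Zr(H)Cl (1 equiv), 8 (3 equiv), CH2Cl2, rt; then NBS, 0 °C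
Reagents that add atoms: N-bromosuccinimide, O=C1CCC(=O)N1Br (bromine of 10); Cp2Zr(H)Cl, [H][Zr](Cl)(C1C=CC=C1)C1C=CC=C1 (zirconocene chloride unit of 9 only)
Why: Schwartz hydrozirconation adds Zr–H syn and anti-Markovnikov to one terminal alkyne, and bromodezirconation with NBS proceeds with retention, so the bromoalkene should be purely E. The threefold excess of 8 keeps double addition statistically low, and unreacted 8 is removed by distillation.

Step 6
Reactants: 10 (E)-1-bromodec-1-en-9-yne
Product: 12 (1E,9E)-1-bromo-10-iododeca-1,9-diene, via (1E,9E)-10-bromodeca-1,9-dien-1-ylzirconocene chloride 11 (not isolated)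
Conditions: Cp2Zr(H)Cl (1.2 equiv), CH2Cl2, rt; then I2, 0 °C
Reagents that add atoms: iodine, II (iodine of 12); Cp2Zr(H)Cl, [H][Zr](Cl)(C1C=CC=C1)C1C=CC=C1 (zirconocene chloride unit of 11 only)
Why: Second Schwartz hydrozirconation, now followed by iodinolysis with retention; the terminal alkyne reacts far faster with the zirconium hydride than the 1,2-disubstituted bromoalkene, so the E-bromoalkene should survive and the new iodoalkene should be E.

Step 7
Reactants: 7 methyl 4-[(2R,5S)-5-ethynyloxolan-2-yl]butanoate; 12 (1E,9E)-1-bromo-10-iododeca-1,9-diene
Product: 13 Mutafran C, methyl 4-[(2R,5S)-5-[(3E,11E)-12-bromododeca-3,11-dien-1-yn-1-yl]oxolan-2-yl]butanoate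
Conditions: Pd(PPh3)4 (5 mol%), CuI (10 mol%), i-Pr2NH, THF, 0 °C to rt; 12 (1.3 equiv)
Reagents that add atoms: none
Why: Sonogashira coupling; zerovalent palladium inserts into an alkenyl C–I bond much faster than into an alkenyl C–Br bond at or below room temperature, so with 12 in slight excess only the iodide terminus should couple, with retention of the E geometry. The secondary amine is too weak a base to touch the ester or C8–H.

## Compound list

1 | pent-4-enoyl chloride | C=CCCC(=O)Cl | starting material
2 | (triisopropylsilyl)acetylene [ethynyltri(propan-2-yl)silane] | C#C[Si](C(C)C)(C(C)C)C(C)C | starting material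
3 | 1-(triisopropylsilyl)hept-6-en-1-yn-3-one | C=CCCC(=O)C#C[Si](C(C)C)(C(C)C)C(C)C | intermediate
4 | (S)-1-(triisopropylsilyl)hept-6-en-1-yn-3-ol | C=CCC[C@@H](C#C[Si](C(C)C)(C(C)C)C(C)C)O | intermediate
5 | methyl acrylate | C=CC(=O)OC | starting material
6 | methyl 4-[(2R,5S)-5-[(triisopropylsilyl)ethynyl]oxolan-2-yl]butanoate | COC(=O)CCC[C@@H]1CC[C@@H](C#C[Si](C(C)C)(C(C)C)C(C)C)O1 | intermediate
7 | methyl 4-[(2R,5S)-5-ethynyloxolan-2-yl]butanoate | COC(=O)CCC[C@@H]1CC[C@@H](C#C)O1 | intermediate
8 | deca-1,9-diyne | C#CCCCCCCC#C | starting material
9 | chlorobis(cyclopentadienyl)[(1E)-dec-1-en-9-yn-1-yl]zirconium (formed in the flask) | Cl[Zr](/C=C/CCCCCCC#C)(C1C=CC=C1)C1C=CC=C1 | intermediate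
10 | (E)-1-bromodec-1-en-9-yne | Br/C=C/CCCCCCC#C | intermediate
11 | [(1E,9E)-10-bromodeca-1,9-dien-1-yl]chlorobis(cyclopentadienyl)zirconium (formed in the flask) | Cl[Zr](/C=C/CCCCCC/C=C/Br)(C1C=CC=C1)C1C=CC=C1 | intermediate
12 | (1E,9E)-1-bromo-10-iododeca-1,9-diene | Br/C=C/CCCCCC/C=C/I | intermediate
13 | Mutafran C, methyl 4-[(2R,5S)-5-[(3E,11E)-12-bromododeca-3,11-dien-1-yn-1-yl]oxolan-2-yl]butanoate | COC(=O)CCC[C@@H]1CC[C@@H](C#C/C=C/CCCCCC/C=C/Br)O1 | target

## Step count and least certain steps

Total: 7 steps. Longest linear sequence: 5 steps (1, 2, 3, 4, 7); the tail 12 is made in 2 steps (5, 6).

**Step 3 (key step).** Most likely to go wrong: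
- hydrogen-atom transfer to the C4 radical before it meets the acrylate, which would lose the ester arm;
- a second acrylate addition before the final hydrogen transfer;
- erosion of trans selectivity because the alkynyl group is sterically slim;
- competing oxidation of the propargylic carbinol by the cobalt–dioxygen system.

The fallback separates ring closure from C–C bond formation; it sets out from 4 and returns at 6. The classical oxidative-termination variant, with the divalent cobalt complex Co(modp)2 (modp = 1-morpholinocarbamoyl-4,4-dimethylpentane-1,3-dionate), O2 and catalytic t-BuOOH in i-PrOH at 55 °C, should give [(2S,5S)-5-[(triisopropylsilyl)ethynyl]oxolan-2-yl]methanol F1. As a polar alcohol, F1 can be freed of any cis isomer by chromatography. Iodination with I2, PPh3 and imidazole would give {[(2S,5S)-5-(iodomethyl)oxolan-2-yl]ethynyl}tri(propan-2-yl)silane F2. A Giese addition of F2 to 5 with (Me3Si)3SiH and AIBN in toluene at 80 °C regenerates the same C4 radical under conditions where only capture and reduction have to be balanced, and leads to 6.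

**Step 7.** Most likely to go wrong: loss of discrimination between the two alkenyl halides, with oxidative addition into the C–Br bond of 12 or 13 causing double coupling, and oxidative homocoupling of the alkyne. The fallback removes the second halide from the coupling; it sets out from 7 and returns at 13, making 10 and 12 unnecessary. Purchased non-8-yn-1-ol F3 is hydrozirconated with excess Cp2Zr(H)Cl and iodinated to (E)-9-iodonon-8-en-1-ol F4. Sonogashira coupling of F4 with 7 under the conditions of step 7 should give methyl 4-[(2R,5S)-5-[(3E)-11-hydroxyundec-3-en-1-yn-1-yl]oxolan-2-yl]butanoate F5. Dess–Martin oxidation gives methyl 4-[(2R,5S)-5-[(3E)-11-oxoundec-3-en-1-yn-1-yl]oxolan-2-yl]butanoate F6. Takai bromo-olefination of F6 (CHBr3, CrBr2 made from CrBr3 and LiAlH4, THF) then installs the C19=C20–Br unit of 13. The price is two more steps and a less secure E geometry at C19=C20.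

**Step 5.** Most likely to go wrong: over-reaction at the second, identical alkyne and a hard separation of three non-polar products. The fallback uses a starting material whose ends are already different: purchased non-8-yn-1-ol F3 takes the place of 8, and the sequence returns at 10. Dess–Martin oxidation of F3 gives non-8-ynal F7, and Takai bromo-olefination of F7 (CHBr3, CrBr2, THF) gives 10, with E selectivity as the weak point.

**Step 1.** Most likely to go wrong: ketene formation from the enolisable acid chloride under amine, and decarbonylation at palladium. The fallback reaches the ketone by addition and oxidation; it sets out from 2 and returns at 3. Lithiation of 2 (n-BuLi, THF, −78 °C) and addition to purchased pent-4-enal F8 gives rac-1-(triisopropylsilyl)hept-6-en-1-yn-3-ol F9. Oxidation of F9 with MnO2 in CH2Cl2 gives 3, at the cost of one extra step.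

## Further compounds

F1 | step 3 | [(2S,5S)-5-[(triisopropylsilyl)ethynyl]oxolan-2-yl]methanol | OC[C@@H]1CC[C@@H](C#C[Si](C(C)C)(C(C)C)C(C)C)O1
F2 | step 3 | {[(2S,5S)-5-(iodomethyl)oxolan-2-yl]ethynyl}tri(propan-2-yl)silane | IC[C@@H]1CC[C@@H](C#C[Si](C(C)C)(C(C)C)C(C)C)O1
F3 | step 7 | non-8-yn-1-ol | OCCCCCCCC#C
F4 | step 7 | (E)-9-iodonon-8-en-1-ol | OCCCCCCC/C=C/I
F5 | step 7 | methyl 4-[(2R,5S)-5-[(3E)-11-hydroxyundec-3-en-1-yn-1-yl]oxolan-2-yl]butanoate | COC(=O)CCC[C@@H]1CC[C@@H](C#C/C=C/CCCCCCCO)O1
F6 | step 7 | methyl 4-[(2R,5S)-5-[(3E)-11-oxoundec-3-en-1-yn-1-yl]oxolan-2-yl]butanoate | COC(=O)CCC[C@@H]1CC[C@@H](C#C/C=C/CCCCCCC=O)O1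
F7 | step 5 | non-8-ynal | O=CCCCCCCC#C
F8 | step 1 | pent-4-enal | C=CCCC=O
F9 | step 1 | rac-1-(triisopropylsilyl)hept-6-en-1-yn-3-ol | C=CCCC(C#C[Si](C(C)C)(C(C)C)C(C)C)O
A1 | alternative 1 | (E)-dodec-8-en-10-yn-1-yl 4-[(2R,5S)-5-(prop-1-yn-1-yl)oxolan-2-yl]butanoate | CC#C/C=C/CCCCCCCOC(=O)CCC[C@@H]1CC[C@@H](C#CC)O1
A2 | alternative 1 | C1–O–C19 lactone of (5R,8S,11E)-5,8-epoxy-19-hydroxynonadec-11-en-9-ynoic acid (oxolane-bridged 19-membered macrolactone) | O=C1CCC[C@@H]2CC[C@@H](C#C/C=C/CCCCCCCO1)O2
A3 | alternative 1 | but-2-yne | CC#CC
A4 | alternative 2 | meso-(2R,5S)-1,2:5,6-diepoxyhexane | C1O[C@@H]1CC[C@H]1CO1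
A5 | alternative 2 | (2S,5S)-oxolane-2,5-diyldimethanol | OC[C@@H]1CC[C@@H](CO)O1
A6 | alternative 3 | (S)-4-(allyloxy)-5-(tert-butyldiphenylsilyloxy)-1-diazopentan-2-one | [N-]=[N+]=CC(=O)C[C@H](OCC=C)CO[Si](c1ccccc1)(c1ccccc1)C(C)(C)C
A7 | alternative 3 | (2R,5S)-2-allyl-5-(tert-butyldiphenylsilyloxymethyl)oxolan-3-one | C=CC[C@@H]1C(=O)C[C@@H](CO[Si](c2ccccc2)(c2ccccc2)C(C)(C)C)O1
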